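Compound numbers are those of the steps and the compound list below. Oxolane atoms are called O1, C2 (aryl), C3 (bears C9), C4 (bears C7'), C5; the six-membered precursor is numbered O1, C2, C3 (C=O), C4, C5, C6 and is always called "oxanone".

## Analysis of the target

The target is the 9-O-(E)-caffeoyl ester of (−)-lariciresinol: an oxolane with a guaiacyl ring on C2, the acylated hydroxymethyl carbon C9 on C3 and a guaiacylmethyl arm (C7') on C4. The SMILES reads as (2R,3S,4S): the aryl on C2 is trans to C9, C9 is cis to C7', and the aryl and the arylmethyl arm are therefore trans across the ring. This is not the all-trans arrangement that a free equilibration of C2 and C3 would reach, so the centres must be fixed in a set order. The sensitive groups are the p-hydroxybenzylic ether at C2 (acid ionises it, leading to epimerisation or Friedel–Crafts closure to an aryltetralin), the cinnamate (hydrogenation, conjugate addition, acyl cleavage), the catechol and the free phenols. The difficulty lies in three contiguous stereocentres on a flexible ring and in acylating one primary alcohol beside four phenols. The strategy rests on C9 being a single carbon on C3 next to the oxygen-bearing benzylic C2. If C9 is read as a former ring carbonyl carbon bonded to C2, the oxolane is the ring-contracted form of a 2-aryl-5-(arylmethyl)oxan-3-one, whose two substituents are 1,4-related and whose C2 is epimerisable.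

## Retrosynthetic reasoning

**Ester and protecting groups (28 ⇐ 27 ⇐ 23 + 26).** The caffeate C9–O bond is cut last, because the cinnamate and catechol tolerate neither hydride, alkoxide nor light. All four phenols are silyl ethers, so one fluoride treatment under buffered conditions releases them without acid or hydrogen. The forward coupling must acylate only the primary alcohol of 23, which is secured by the phenols being masked.

**Ring contraction (23 ⇐ 22 ⇐ 19).** The C2–C3 bond is cut and C2 is reconnected to C9, which turns the oxolane ester 22 into the diazo oxanone 19. This is the best place to cut because C9 then arrives at the ester level, distinct from every other oxygen function, and the trans relation of aryl and arylmethyl arm is inherited from a six-membered ring. The forward step must move C2 with retention, avoid a hydride shift to the carbene carbon, and leave C3 in the configuration in which the ester is trans to the aryl.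

**Diazo group (19 ⇐ 18 ⇐ 17).** The diazo carbon is C4 of the oxanone. Formylation is the activating step because C2 has only one hydrogen and cannot hold a stable formyl enolate, so the thermodynamic sink is the C4 hydroxymethylidene compound 18. Diazo transfer with loss of the formyl group then gives 19.

**Oxanone ring (17 ⇐ 15 ⇐ 13).** The O1–C2 bond is cut. In the forward direction the styrene of 13 is epoxidised and the primary hydroxyl opens the epoxide at the benzylic carbon, which the electron-rich aryl activates. Oxidation of the ring alcohol erases C3, and C2 next to the ketone is equilibrated, so neither the alkene geometry nor the face of epoxidation matters.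

**Styrene (13 ⇐ 11 + 12).** The C=C bond is cut by cross-metathesis of a terminal alkene with a styrene; both partners come from the same aldehyde 2.

**The one fixed stereocentre (11 ⇐ 10 ⇐ 8 + 4).** The bond between the future C4 of the oxolane and C7' is made by auxiliary-controlled alkylation. This centre cannot be corrected later, and it governs C2 and C3, so it is set with a predictable sense and in diastereomerically pure form. Relaying chirality from an enolisable C2 to this carbon by a 1,4-addition to a pyranone was not adopted: C2 is the very centre that is afterwards equilibrated, so any leakage in that remote induction would appear as loss of enantiomeric purity. The imide 8 comes from 5 and 6; the bromide 4 and the styrene 12 come from 2 and hence from 1; the acid 26 comes from 24.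

## Alternatives that were turned down

**Alternative 1:** The ring is cut at C4–C5. A homopropargylic benzylic alcohol is converted into its acetoxymethyl ether A2. SnBr4 (tetravalent tin) removes acetate to leave a formaldehyde-derived oxocarbenium ion on O1, the aryl alkyne attacks it through C4 (5-exo-dig with respect to the alkyne), and bromide quenches the vinyl cation at C7' to give the bromo(aryl)methylidene oxolane A1.
- For it: C2 and C3 are set beforehand by acyclic chemistry and are not epimerisable, which is stronger than the two equilibria of the chosen route; C9 is already at the alcohol level.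
- Against it: the cation CH2=O1(+)–C2–C3–C4≡C7' is set up for a 2-oxonia-Cope shift that breaks C2–C3, and the electron-rich aryl on C2 favours exactly that, so C2 and C3 may scramble or the chain may fragment. The strong Lewis acid also faces an ionisable p-silyloxybenzylic ether. The key step sets no stereocentre: C4 still needs debromination and a face-selective hydrogenation of a styrenyl alkene beside a benzylic C2–O bond prone to hydrogenolysis.
- Comparison: the chosen route fixes C4 first, uses no Lewis acid on the 2-aryl ether and needs no late hydrogenation.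

**Alternative 2:** The only bond made in the key step is O1–C5 of a relay lactone. A flavin- and NADPH-dependent Baeyer–Villiger monooxygenase inserts oxygen from O2 into one of the two enantiotopic C–C(=O) bonds of the 3-(arylmethyl)cyclobutanone A4 and gives the (S)-β-(arylmethyl)-γ-butyrolactone A3.
- For it: it is catalytic, needs no auxiliary and reaches A3 in few steps. The chemistry after A3 (aldol with an aryl aldehyde, reduction, acid ring closure) sets C2 and C3 more reliably than the chosen route does. On step economy and on stereochemical safety downstream it is as strong or stronger.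
- Against it: the key step builds one centre of a relay compound and nothing of the oxolane, whose lactone must be opened and re-closed. The sense and level of enzyme selectivity for a substrate with a bulky silyloxyaryl group would have to be found by screening, with cofactor recycling on top.
- Comparison: the chosen route sets the same centre with an auxiliary of known sense and makes the oxolane with C9 attached in one event. The lactone chemistry is kept as the fallback for the key step.

**Alternative 3:** The ring is cut at C3–C4. Cp2TiCl (trivalent titanium, from Cp2TiCl2 and zinc) opens the terminal epoxide of the epoxy cinnamyl ether A6 to a C3 radical, which adds 5-exo-trig to the cinnamyl alkene. The benzylic C7' radical is reduced by a second equivalent and protonated, giving the bis-silyl ether of (−)-lariciresinol A5 with free C9–OH.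
- For it: ring, C3–C4 bond, two stereocentres and the C9 alcohol arise in one step. It is clearly shorter, and the chair-like radical transition state favours 2,3-trans-3,4-cis kinetically, whereas the chosen route leaves C3 to an equilibrium.
- Against it: the selectivity is kinetic, rests on small energy differences and cannot be corrected afterwards. A6 needs an enantiopure benzylic ether centre next to an epoxide, and etherifying that hindered alkoxide invites Payne rearrangement. Titanium is used in more than stoichiometric amount.
- Comparison: the chosen route fixes C4 by auxiliary instead of relay from C2, and its two other centres are under thermodynamic control, so wrong isomers can be recycled.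

Key step: step 13

Remark on the chemistry: the two phenols of the lignan core are carried as triisopropylsilyl ethers in place of tert-butyldimethylsilyl ethers, since these should better survive the alkoxide and hydride steps and still leave with fluoride. In names, Ar = 3-methoxy-4-[tri(propan-2-yl)silyloxy]phenyl.

## Route

Step 1
Reactants: 1 vanillin
Product: 2 3-methoxy-4-[tri(propan-2-yl)silyloxy]benzaldehyde (Ar–CHO)
Conditions: TIPSCl, imidazole, DMF, 0 °C to rt
Reagents that add atoms: chlorotri(propan-2-yl)silane, CC(C)[Si](Cl)(C(C)C)C(C)C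
Why: Imidazole-promoted silylation of a phenol; the aldehyde is inert.

Step 2
Reactants: 2 Ar–CHO
Product: 3 Ar-methanol
Conditions: NaBH4, MeOH–THF, 0 °C
Reagents that add atoms: none
Why: Borohydride reduction of an aryl aldehyde; the aryl silyl ether should survive the short, cold reaction.

Step 3
Reactants: 3 Ar-methanol
Product: 4 Ar-methyl bromide, [4-(bromomethyl)-2-methoxyphenoxy]tri(propan-2-yl)silane
Conditions: CBr4, PPh3, CH2Cl2, 0 °C; used at once
Reagents that add atoms: tetrabromomethane, BrC(Br)(Br)Br
Why: Appel bromination under neutral conditions, which avoids HBr and so spares the silyl ether; the electron-rich benzylic bromide is not stored.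

Step 4
Reactants: 5 (4S)-4-benzyl-1,3-oxazolidin-2-one; 6 pent-4-enoyl chloride
Product: 8 (4S)-4-benzyl-3-(pent-4-enoyl)-1,3-oxazolidin-2-one, via lithium oxazolidinide 7 (not isolated)
Conditions: n-BuLi, THF, −78 °C; then 6, −78 to 0 °C
Reagents that add atoms: none
Why: N-acylation of the lithiated auxiliary with an acid chloride.

Step 5
Reactants: 8 the imide; 4 Ar-methyl bromide
Product: 10 (4S)-4-benzyl-3-[(2R)-2-(Ar-methyl)pent-4-enoyl]-1,3-oxazolidin-2-one, via sodium Z-enolate 9 (not isolated)
Conditions: NaN(SiMe3)2, THF, −78 °C; then 4, −78 to −40 °C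
Reagents that add atoms: none
Why: Evans alkylation: the chelated Z-enolate is attacked by the benzylic bromide on the face away from the auxiliary's benzyl group, which with the (S)-auxiliary gives the (2R) centre (future C4 of the oxolane). The minor diastereomer is removed by chromatography.

Step 6
Reactants: 10 the alkylated imide
Product: 11 (2R)-2-(Ar-methyl)pent-4-en-1-ol
Conditions: LiBH4, MeOH (1 equiv), THF, 0 °C
Reagents that add atoms: none
Why: Reductive cleavage of the N-acyl oxazolidinone to the primary alcohol without touching the α-centre; the auxiliary is recovered.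

Step 7
Reactants: 2 Ar–CHO
Product: 12 Ar-ethene, (4-ethenyl-2-methoxyphenoxy)tri(propan-2-yl)silane
Conditions: Ph3PCH3Br, n-BuLi, THF, 0 °C; then 2, 0 °C to rt
Reagents that add atoms: methyltriphenylphosphonium bromide, C[P+](c1ccccc1)(c1ccccc1)c1ccccc1.[Br-]
Why: Wittig methylenation; the ylide is preformed so that no free strong base meets the silyl ether.

Step 8
Reactants: 11 the pentenol; 12 Ar-ethene (excess)
Product: 13 (2R,4E)-5-Ar-2-(Ar-methyl)pent-4-en-1-ol
Conditions: second-generation Hoveyda–Grubbs catalyst RuCl2(H2IMes)(=CH-C6H4-2-OiPr) (5 mol %), CH2Cl2, 40 °C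
Reagents that add atoms: none
Why: Cross-metathesis of a terminal alkene with a slowly dimerising styrene, driven by loss of ethene. The E isomer should dominate, but the geometry is irrelevant because both alkene carbons lose their configuration later.

Step 9
Reactants: 13 the styrenyl alcohol
Product: 15 (5S)-2-Ar-5-(Ar-methyl)oxan-3-ol (mixture at C2 and C3), via trans-epoxide 14 (not isolated)
Conditions: mCPBA, NaHCO3, CH2Cl2, 0 °C; then camphor-10-sulfonic acid (cat.), 0 °C
Reagents that add atoms: 3-chloroperoxybenzoic acid, OOC(=O)c1cccc(Cl)c1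
Why: Prilezhaev epoxidation followed by acid-catalysed hydroxy-epoxide cyclisation. The p-silyloxyaryl group stabilises positive charge at the benzylic carbon, so the primary hydroxyl should attack there (6-endo) and not at the other epoxide carbon (5-exo). The configurations created at C2 and C3 are not needed, since C3 is oxidised and C2 equilibrated in step 10.

Step 10
Reactants: 15 the oxanol mixture
Product: 17 (2S,5S)-2-Ar-5-(Ar-methyl)oxan-3-one (2,5-trans), via cis-ketone 16 (not isolated)
Conditions: Dess–Martin periodinane, NaHCO3, CH2Cl2, 0 °C to rt; work-up; then DBU (0.2 equiv), CH2Cl2, rt, under argon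
Reagents that add atoms: none
Why: Dess–Martin oxidation gives the ketone as a C2 mixture; DBU then epimerises the acidic C2–H (benzylic, α to oxygen and carbonyl) towards the isomer with both substituents equatorial. The bias is estimated to be moderate, so residual 16 is separated and re-equilibrated.

Step 11
Reactants: 17 the trans ketone
Product: 18 (2S,4Z,5S)-2-Ar-5-(Ar-methyl)-4-(hydroxymethylidene)oxan-3-one
Conditions: NaH, HCO2Et, EtOH (cat.), THF, 0 °C to rt
Reagents that add atoms: ethyl formate, CCOC=O
Why: Claisen formylation is reversible at C2, which cannot form a stable formyl enolate, so the product funnels to the C4 hydroxymethylidene enolate.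

Step 12
Reactants: 18 the hydroxymethylidene ketone
Product: 19 (2S,5S)-2-Ar-5-(Ar-methyl)-4-diazooxan-3-one
Conditions: MsN3, Et3N, MeCN, 0 °C to rt; chromatography
Reagents that add atoms: methanesulfonyl azide, CS(=O)(=O)N=[N+]=[N-]
Why: Regitz deformylative diazo transfer: the enolate adds to the azide and the formyl group leaves as N-formyl sulfonamide. Any 2,5-cis isomer formed by C2 exchange in step 11 is removed here and can be returned with catalytic DBU.

Step 13
Reactants: 19 the diazo oxanone
Product: 22 methyl (2R,3R,4S)-2-Ar-4-(Ar-methyl)oxolane-3-carboxylate (2,3-trans, 3,4-cis), via ketene 20 (not isolated), via C3-epimeric ester 21 (not isolated)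
Conditions: hν (365 nm), MeOH (degassed), 10 °C; then NaOMe (0.2 equiv), 0 °C to rt
Reagents that add atoms: methanol, CO
Why: Excitation of the diazo ketone, which the ring holds s-cis, should expel N2 in concert with a suprafacial 1,2-shift of C2 from the carbonyl carbon (future C9) to the diazo carbon (future C3); this makes the C2–C3 bond and contracts the oxanone to the oxolane, the closest known reaction type being the photochemical Wolff ring contraction of cyclic α-diazo ketones in an alcohol. The oxolane is closed by contraction and not by an end-to-end cyclisation, so no Baldwin mode applies, and C2 keeps its configuration because it stays bonded on the same face throughout. Methanol adds to the exocyclic ketene 20 and the ester enol tautomerises to 21 and 22, which creates C3. Catalytic methoxide in the same solution then puts C3 under thermodynamic control: the ester should prefer the face away from the aryl bound directly to C2, which places it cis to the more flexible arylmethyl arm on C4 and gives 22. Rearrangement is favoured over a 1,2-hydride shift from the neighbouring CH by direct irradiation at a wavelength that only the diazo ketone absorbs and by the absence of metal catalysts. C4 has no acidic hydrogen and is untouched, and methyl ester and methoxide are matched so that no transesterification occurs. Residual 21 is separated and re-equilibrated.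

Step 14
Reactants: 22 the methyl ester
Product: 23 [(2R,3S,4S)-2-Ar-4-(Ar-methyl)oxolan-3-yl]methanol
Conditions: LiAlH4, THF, 0 °C
Reagents that add atoms: none
Why: Hydride reduction of the ester to the C9 alcohol is fast at 0 °C and should not epimerise C3; the descriptor at C3 changes only because the priorities change.

Step 15
Reactants: 24 caffeic acid
Product: 26 (2E)-3-{3,4-bis[tert-butyl(dimethyl)silyloxy]phenyl}prop-2-enoic acid, via silyl ester 25 (not isolated)
Conditions: TBSCl, imidazole, DMF, rt; then AcOH–THF–H2O, rt
Reagents that add atoms: tert-butyl(chloro)dimethylsilane, CC(C)(C)[Si](C)(C)Cl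
Why: Exhaustive silylation followed by selective hydrolysis of the silyl ester, which is far more labile than the aryl silyl ethers.

Step 16
Reactants: 23 the alcohol; 26 the protected caffeic acid
Product: 27 [(2R,3S,4S)-2-Ar-4-(Ar-methyl)oxolan-3-yl]methyl (2E)-3-{3,4-bis[tert-butyl(dimethyl)silyloxy]phenyl}prop-2-enoate
Conditions: EDC·HCl, DMAP, CH2Cl2, 0 °C to rt
Reagents that add atoms: none
Why: Steglich esterification of an unhindered primary alcohol; with all phenols silylated, only the C9 hydroxyl can be acylated.

Step 17
Reactants: 27 the fully silylated ester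
Product: 28 the target, [(2R,3S,4S)-2-(4-hydroxy-3-methoxyphenyl)-4-[(4-hydroxy-3-methoxyphenyl)methyl]oxolan-3-yl]methyl (2E)-3-(3,4-dihydroxyphenyl)prop-2-enoate
Conditions: Bu4NF, AcOH, THF (degassed), 0 °C to rt
Reagents that add atoms: none
Why: Fluoride cleaves all four aryl silyl ethers. Acetic acid buffers the phenoxides, which should prevent acyl transfer, ester cleavage and catechol oxidation, and no acid strong enough to ionise C2 is present.

## Compound list

1 | vanillin | COc1cc(C=O)ccc1O | starting material
2 | 3-methoxy-4-[tri(propan-2-yl)silyloxy]benzaldehyde | COc1cc(C=O)ccc1O[Si](C(C)C)(C(C)C)C(C)C | intermediate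
3 | {3-methoxy-4-[tri(propan-2-yl)silyloxy]phenyl}methanol | COc1cc(CO)ccc1O[Si](C(C)C)(C(C)C)C(C)C | intermediate
4 | [4-(bromomethyl)-2-methoxyphenoxy]tri(propan-2-yl)silane | COc1cc(CBr)ccc1O[Si](C(C)C)(C(C)C)C(C)C | intermediate
5 | (4S)-4-benzyl-1,3-oxazolidin-2-one | O=C1N[C@@H](Cc2ccccc2)CO1 | starting material
6 | pent-4-enoyl chloride | C=CCCC(Cl)=O | starting material
7 | lithium salt of 5 (N-lithio oxazolidinone) | [Li+].O=C1[N-][C@@H](Cc2ccccc2)CO1 | intermediate
8 | (4S)-4-benzyl-3-(pent-4-enoyl)-1,3-oxazolidin-2-one | C=CCCC(=O)N1[C@@H](Cc2ccccc2)COC1=O | intermediate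
9 | sodium (Z)-enolate of 8 | [Na+].[O-]/C(=C\CC=C)N1[C@@H](Cc2ccccc2)COC1=O | intermediate
10 | (4S)-4-benzyl-3-[(2R)-2-(Ar-methyl)pent-4-enoyl]-1,3-oxazolidin-2-one | COc1cc(C[C@@H](CC=C)C(=O)N2[C@@H](Cc3ccccc3)COC2=O)ccc1O[Si](C(C)C)(C(C)C)C(C)C | intermediate
11 | (2R)-2-(Ar-methyl)pent-4-en-1-ol | COc1cc(C[C@@H](CC=C)CO)ccc1O[Si](C(C)C)(C(C)C)C(C)C | intermediate
12 | (4-ethenyl-2-methoxyphenoxy)tri(propan-2-yl)silane | COc1cc(C=C)ccc1O[Si](C(C)C)(C(C)C)C(C)C | intermediate
13 | (2R,4E)-5-Ar-2-(Ar-methyl)pent-4-en-1-ol | COc1cc(C[C@@H](C/C=C/c2ccc(O[Si](C(C)C)(C(C)C)C(C)C)c(OC)c2)CO)ccc1O[Si](C(C)C)(C(C)C)C(C)C | intermediate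
14 | (2S)-2-(Ar-methyl)-3-(trans-3-Ar-oxiran-2-yl)propan-1-ol, both epoxide diastereomers (same spatial arrangement at C2 as in 13) | COc1cc(C[C@@H](CC2OC2c3ccc(O[Si](C(C)C)(C(C)C)C(C)C)c(OC)c3)CO)ccc1O[Si](C(C)C)(C(C)C)C(C)C | intermediate
15 | (5S)-2-Ar-5-(Ar-methyl)oxan-3-ol, mixture at C2 and C3 | COc1cc(C[C@@H]2COC(c3ccc(O[Si](C(C)C)(C(C)C)C(C)C)c(OC)c3)C(O)C2)ccc1O[Si](C(C)C)(C(C)C)C(C)C | intermediate
16 | (2R,5S)-2-Ar-5-(Ar-methyl)oxan-3-one (2,5-cis) | COc1cc(C[C@@H]2CO[C@H](c3ccc(O[Si](C(C)C)(C(C)C)C(C)C)c(OC)c3)C(=O)C2)ccc1O[Si](C(C)C)(C(C)C)C(C)C | intermediate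
17 | (2S,5S)-2-Ar-5-(Ar-methyl)oxan-3-one (2,5-trans) | COc1cc(C[C@@H]2CO[C@@H](c3ccc(O[Si](C(C)C)(C(C)C)C(C)C)c(OC)c3)C(=O)C2)ccc1O[Si](C(C)C)(C(C)C)C(C)C | intermediate
18 | (2S,4Z,5S)-2-Ar-5-(Ar-methyl)-4-(hydroxymethylidene)oxan-3-one | COc1cc(C[C@@H]2CO[C@@H](c3ccc(O[Si](C(C)C)(C(C)C)C(C)C)c(OC)c3)C(=O)/C2=C\O)ccc1O[Si](C(C)C)(C(C)C)C(C)C | intermediate
19 | (2S,5S)-2-Ar-5-(Ar-methyl)-4-diazooxan-3-one | COc1cc(C[C@@H]2CO[C@@H](c3ccc(O[Si](C(C)C)(C(C)C)C(C)C)c(OC)c3)C(=O)C2=[N+]=[N-])ccc1O[Si](C(C)C)(C(C)C)C(C)C | intermediate
20 | (2S,4S)-2-Ar-4-(Ar-methyl)-3-(oxomethylidene)oxolane (ketene) | COc1cc(C[C@@H]2CO[C@@H](c3ccc(O[Si](C(C)C)(C(C)C)C(C)C)c(OC)c3)C2=C=O)ccc1O[Si](C(C)C)(C(C)C)C(C)C | intermediate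
21 | methyl (2R,3S,4S)-2-Ar-4-(Ar-methyl)oxolane-3-carboxylate (2,3-cis, 3,4-trans) | COc1cc(C[C@@H]2CO[C@@H](c3ccc(O[Si](C(C)C)(C(C)C)C(C)C)c(OC)c3)[C@H]2C(=O)OC)ccc1O[Si](C(C)C)(C(C)C)C(C)C | intermediate
22 | methyl (2R,3R,4S)-2-Ar-4-(Ar-methyl)oxolane-3-carboxylate (2,3-trans, 3,4-cis) | COc1cc(C[C@@H]2CO[C@@H](c3ccc(O[Si](C(C)C)(C(C)C)C(C)C)c(OC)c3)[C@@H]2C(=O)OC)ccc1O[Si](C(C)C)(C(C)C)C(C)C | intermediate
23 | [(2R,3S,4S)-2-Ar-4-(Ar-methyl)oxolan-3-yl]methanol | COc1cc(C[C@@H]2CO[C@@H](c3ccc(O[Si](C(C)C)(C(C)C)C(C)C)c(OC)c3)[C@@H]2CO)ccc1O[Si](C(C)C)(C(C)C)C(C)C | intermediate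
24 | caffeic acid | OC(=O)/C=C/c1ccc(O)c(O)c1 | starting material
25 | tert-butyl(dimethyl)silyl (2E)-3-{3,4-bis[tert-butyl(dimethyl)silyloxy]phenyl}prop-2-enoate | CC(C)(C)[Si](C)(C)OC(=O)/C=C/c1ccc(O[Si](C)(C)C(C)(C)C)c(O[Si](C)(C)C(C)(C)C)c1 | intermediate
26 | (2E)-3-{3,4-bis[tert-butyl(dimethyl)silyloxy]phenyl}prop-2-enoic acid | OC(=O)/C=C/c1ccc(O[Si](C)(C)C(C)(C)C)c(O[Si](C)(C)C(C)(C)C)c1 | intermediate
27 | [(2R,3S,4S)-2-Ar-4-(Ar-methyl)oxolan-3-yl]methyl (2E)-3-{3,4-bis[tert-butyl(dimethyl)silyloxy]phenyl}prop-2-enoate | COc1cc(C[C@@H]2CO[C@@H](c3ccc(O[Si](C(C)C)(C(C)C)C(C)C)c(OC)c3)[C@@H]2COC(=O)/C=C/c2ccc(O[Si](C)(C)C(C)(C)C)c(O[Si](C)(C)C(C)(C)C)c2)ccc1O[Si](C(C)C)(C(C)C)C(C)C | intermediate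
28 | [(2R,3S,4S)-2-(4-hydroxy-3-methoxyphenyl)-4-[(4-hydroxy-3-methoxyphenyl)methyl]oxolan-3-yl]methyl (2E)-3-(3,4-dihydroxyphenyl)prop-2-enoate | COc1cc(C[C@@H]2CO[C@@H](c3ccc(O)c(OC)c3)[C@@H]2COC(=O)/C=C/c2ccc(O)c(O)c2)ccc1O | target

## Step count and least certain steps

Total: 17 steps. Longest linear sequence: 14 steps (1, 2, 3, 5, 6, 8, 9, 10, 11, 12, 13, 14, 16, 17).

**Step 13 (key step).** Two things may go wrong.
- Nitrogen may be lost through a free carbene, which then undergoes a 1,2-hydride shift from the neighbouring CH to an enone or inserts into the O–H bond of methanol, instead of the concerted shift of C2.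
- The C3 equilibrium may not lie far enough towards 22, because the ester must sit cis to one of its two neighbours and the energy gap is small. Methoxide may also attack the aryl silyl ethers, or the ester enolate may open the ring by β-elimination across C2–O1, which would scramble C2 as well.

The fallback leaves ring contraction altogether. It sets out from 11 and returns to the route at 23.
- Oxidative cleavage of the alkene of 11 (K2OsO4·2H2O cat., NaIO4, 2,6-lutidine, dioxane–water) should give the lactol (4S)-4-(Ar-methyl)oxolan-2-ol F1.
- Oxidation with TEMPO and PhI(OAc)2 should give the lactone (4S)-4-(Ar-methyl)oxolan-2-one F2.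
- Its lithium enolate (LiN(SiMe3)2, THF, −78 °C) adds to aldehyde 2 anti to the arylmethyl arm and gives the trans aldol adduct (3R,4S)-3-[hydroxy(Ar)methyl]-4-(Ar-methyl)oxolan-2-one F3; its carbinol configuration is irrelevant.
- LiAlH4 reduces it to the triol (2S,3S)-2-[hydroxy(Ar)methyl]-3-(Ar-methyl)butane-1,4-diol F4.
- Catalytic camphorsulfonic acid in CH2Cl2 at 0 °C ionises the benzylic carbinol, and the hydroxyl on the arm next to the arylmethyl-bearing carbon closes the oxolane with the aryl trans to C9, giving 23.

**Step 9.** The ring closure may take the wrong course: 5-exo attack at the non-benzylic epoxide carbon, hydride shift in the opened epoxide to a benzyl ketone (Meinwald rearrangement), or capture of the benzylic position by chlorobenzoate. All follow from the high lability of an electron-rich styrene oxide in the presence of a carboxylic acid. The fallback sets out from 13 and returns at 15. Dihydroxylation (OsO4 cat., N-methylmorpholine N-oxide, acetone–water) gives the triol (2S)-5-Ar-2-(Ar-methyl)pentane-1,4,5-triol F5. Catalytic camphorsulfonic acid then ionises only the benzylic carbinol, and the primary hydroxyl closes the six-membered ring. The peracid is thereby removed from the picture and no 5-exo path exists.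

**Step 10.** The thermodynamic discrimination at C2 may be insufficient. An axial side chain on C5 of the oxanone faces only the ring oxygen and the carbonyl carbon, so the trans preference is small and repeated separation and recycling may become laborious. The fallback moves the equilibration to the alcohol stage; it sets out from 15 and returns at 17. Prolonged exposure of 15 to a catalytic acid (camphorsulfonic acid or BF3·OEt2, CH2Cl2, −20 to 0 °C) should reversibly ionise the C2–O1 bond and collect the material as the 2,5-trans oxanol (2S,5S)-2-Ar-5-(Ar-methyl)oxan-3-ol F6. At that stage C3 is tetrahedral, so an axial C5 arm is penalised more strongly. Oxidation with Dess–Martin periodinane and NaHCO3 alone, without amine base, then gives 17. In this variant the diazo group is installed by the low-temperature fallback of step 11, so that C2 is not exchanged again.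

**Step 11.** Formylation may be slow because the enolate population sits almost entirely at C2; C2 is exchanged during the reaction; and the ethoxide formed may attack the aryl silyl ethers. The fallback sets out from 17 and returns at 19. Kinetic deprotonation at the less hindered C4 (LiN(SiMe3)2, THF, −78 °C) and acylation with CF3CO2CH2CF3 gives the trifluoroacetyl ketone (2S,5S)-2-Ar-5-(Ar-methyl)-4-(trifluoroacetyl)oxan-3-one F7. Detrifluoroacetylative diazo transfer (MsN3, Et3N, H2O, MeCN) then gives 19 without alkoxide. Material acylated at C2 cannot accept the diazo group and reverts to 17.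

## Further compounds

F1 | step 13 | (4S)-4-(Ar-methyl)oxolan-2-ol, both anomers | COc1cc(C[C@@H]2COC(O)C2)ccc1O[Si](C(C)C)(C(C)C)C(C)C
F2 | step 13 | (4S)-4-(Ar-methyl)oxolan-2-one | COc1cc(C[C@@H]2COC(=O)C2)ccc1O[Si](C(C)C)(C(C)C)C(C)C
F3 | step 13 | (3R,4S)-3-[hydroxy(Ar)methyl]-4-(Ar-methyl)oxolan-2-one, carbinol epimers | COc1cc(C[C@@H]2COC(=O)[C@H]2C(O)c3ccc(O[Si](C(C)C)(C(C)C)C(C)C)c(OC)c3)ccc1O[Si](C(C)C)(C(C)C)C(C)C
F4 | step 13 | (2S,3S)-2-[hydroxy(Ar)methyl]-3-(Ar-methyl)butane-1,4-diol, carbinol epimers | COc1cc(C[C@H](CO)[C@@H](CO)C(O)c2ccc(O[Si](C(C)C)(C(C)C)C(C)C)c(OC)c2)ccc1O[Si](C(C)C)(C(C)C)C(C)C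
F5 | step 9 | (2S)-5-Ar-2-(Ar-methyl)pentane-1,4,5-triol, diol from syn addition to the E alkene, both facial diastereomers | COc1cc(C[C@@H](CC(O)C(O)c2ccc(O[Si](C(C)C)(C(C)C)C(C)C)c(OC)c2)CO)ccc1O[Si](C(C)C)(C(C)C)C(C)C
F6 | step 10 | (2S,5S)-2-Ar-5-(Ar-methyl)oxan-3-ol, C3 epimers | COc1cc(C[C@@H]2CO[C@@H](c3ccc(O[Si](C(C)C)(C(C)C)C(C)C)c(OC)c3)C(O)C2)ccc1O[Si](C(C)C)(C(C)C)C(C)C
F7 | step 11 | (2S,5S)-2-Ar-5-(Ar-methyl)-4-(trifluoroacetyl)oxan-3-one, keto/enol forms | COc1cc(C[C@@H]2CO[C@@H](c3ccc(O[Si](C(C)C)(C(C)C)C(C)C)c(OC)c3)C(=O)C2C(=O)C(F)(F)F)ccc1O[Si](C(C)C)(C(C)C)C(C)C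
A1 | alternative 1 | 2-aryl-4-[bromo(aryl)methylidene]-3-(silyloxymethyl)oxolane, 2,3-trans, tert-butyldimethylsilyl ethers | COc1cc(/C(Br)=C2/CO[C@@H](c3ccc(O[Si](C)(C)C(C)(C)C)c(OC)c3)[C@@H]2CO[Si](C)(C)C(C)(C)C)ccc1O[Si](C)(C)C(C)(C)C
A2 | alternative 1 | [1,4-diaryl-2-(silyloxymethyl)but-3-yn-1-yl]oxymethyl acetate with the C2 and C3 configurations of A1 | CC(=O)OCO[C@@H](c1ccc(O[Si](C)(C)C(C)(C)C)c(OC)c1)[C@@H](C#Cc1ccc(O[Si](C)(C)C(C)(C)C)c(OC)c1)CO[Si](C)(C)C(C)(C)C
A3 | alternative 2 | (4S)-4-{[4-(tert-butyldimethylsilyloxy)-3-methoxyphenyl]methyl}oxolan-2-one | COc1cc(C[C@@H]2COC(=O)C2)ccc1O[Si](C)(C)C(C)(C)C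
A4 | alternative 2 | 3-{[4-(tert-butyldimethylsilyloxy)-3-methoxyphenyl]methyl}cyclobutan-1-one | COc1cc(CC2CC(=O)C2)ccc1O[Si](C)(C)C(C)(C)C
A5 | alternative 3 | (−)-lariciresinol bis(tert-butyldimethylsilyl) ether, (2R,3S,4S), free C9 hydroxyl | COc1cc(C[C@@H]2CO[C@@H](c3ccc(O[Si](C)(C)C(C)(C)C)c(OC)c3)[C@@H]2CO)ccc1O[Si](C)(C)C(C)(C)C
A6 | alternative 3 | 2-{aryl[(2E)-3-arylprop-2-enyloxy]methyl}oxirane with the C2 configuration of A5, oxirane carbon of either configuration | COc1cc(/C=C/CO[C@@H](c2ccc(O[Si](C)(C)C(C)(C)C)c(OC)c2)C2CO2)ccc1O[Si](C)(C)C(C)(C)C
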